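**Remark on the chemistry.** Locants follow the names used here: bicyclo[3.3.0]octane numbering for 7–10, azulene numbering for 13 and 14. Compounds 5 and 6 are used as epimer mixtures at the bromine-bearing carbon, and 10 may be a C-6 epimer mixture; both centres become sp2 later.

## Retrosynthetic overview

1. The oxirane of 14 comes from α-face epoxidation of the C-6=C-7 alkene of hydroazulene 13.
2. 13 comes from a two-carbon ring expansion of the cis-diquinane silyl peroxide 10 with a vinylphosphonium salt. An alkoxy radical breaks the C-5–C-6 bond of ring B; the C-5 radical adds to the vinyl group (C-8–C-8a bond of 13); the ylide then olefinates the ketone set free by the scission (C-6=C-7 bond of 13).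
3. Enabling feature: in 10 the O–O trigger sits on the tertiary C-6 of ring B, which is bonded to the quaternary, methyl-bearing ring-fusion carbon C-5. Homolysis at oxygen therefore gives a tertiary radical and a methyl ketone from the same bond.
4. 10 comes from 3-methylcyclopent-2-enone by enantioselective conjugate addition of an internal vinylalane (quaternary centre), a Sm(III)-enolate aldol (ring B), convex-face isopropyl addition, Mitsunobu benzoylation and Co-catalysed silylperoxidation.
5. Ring order: ring A (purchased cyclopentenone), ring B (aldol), seven-membered ring (ring B plus two carbons), oxirane.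

Key step: step 6

## Route

Step 1
Reactants: 1 4,4-diethoxybut-1-yne; 2 3-methylcyclopent-2-en-1-one
Product: 5 (3S)-2-bromo-3-(4,4-diethoxybut-1-en-2-yl)-3-methylcyclopentan-1-one, via internal vinylalane 3 (not isolated), via aluminium enolate 4 (not isolated)
Conditions: DIBAL-H, Ni(dppp)Cl2 (3 mol %), THF, 0→22 °C; then 2, chiral sulfonate-NHC–Ag complex (2.5 mol %), CuCl2·2H2O (5 mol %), THF, −30 °C; then NBS, −78 °C
Reagents that add atoms: N-bromosuccinimide BrN1C(=O)CCC1=O
Why: Ni-catalysed α-selective hydroalumination gives the internal vinylalane, its NHC–Cu-catalysed enantioselective conjugate addition to the β-methyl enone builds the quaternary centre (the ligand antipode that gives the 3R enolate is chosen), and the regiodefined aluminium enolate is brominated in situ (enolate α-halogenation).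

Step 2
Reactants: 5 (3S)-2-bromo-3-(4,4-diethoxybut-1-en-2-yl)-3-methylcyclopentan-1-one
Product: 7 (1S,5R,8R)-8-hydroxy-5-methyl-6-methylidenebicyclo[3.3.0]octan-2-one, via bromo keto aldehyde 6 (not isolated)
Conditions: LiBF4, MeCN–H2O (98:2), 23 °C; then SmI2 (2.2 equiv), THF, −78 °C
Reagents that add atoms: water O
Why: Mild acetal hydrolysis frees the aldehyde and SmI2 turns the α-bromo ketone into a regiodefined Sm(III) enolate that closes ring B by an intramolecular Reformatsky-type aldol (5-exo-trig, enolexo); the bicycle can only be cis-fused, which relays the quaternary centre to C-1, and the Sm-bridged chair transition state should place the new hydroxyl on the concave face, syn to the ketone.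

Step 3
Reactants: 7 (1S,5R,8R)-8-hydroxy-5-methyl-6-methylidenebicyclo[3.3.0]octan-2-one
Product: 8 (1S,2R,5R,8R)-5-methyl-6-methylidene-2-(propan-2-yl)bicyclo[3.3.0]octane-2,8-diol
Conditions: iPrMgCl (3 equiv), CeCl3, THF, −78→−40 °C
Reagents that add atoms: isopropylmagnesium chloride CC(C)[Mg]Cl
Why: Organocerium 1,2-addition (Imamoto conditions) suppresses enolisation and retro-aldol, and the nucleophile should enter from the open convex face of the cis-bicyclo[3.3.0]octanone, giving isopropyl exo and the tertiary hydroxyl endo.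

Step 4
Reactants: 8 (1S,2R,5R,8R)-5-methyl-6-methylidene-2-(propan-2-yl)bicyclo[3.3.0]octane-2,8-diol
Product: 9 (1S,2R,5R,8S)-5-methyl-6-methylidene-2-(propan-2-yl)bicyclo[3.3.0]octane-2,8-diol 8-benzoate
Conditions: PhCO2H, PPh3, DIAD, toluene, 0→23 °C
Reagents that add atoms: benzoic acid OC(=O)c1ccccc1
Why: Mitsunobu esterification acylates only the secondary alcohol and inverts it (SN2 by benzoate from the convex face), turning the endo carbinol into the required exo benzoate while the tertiary alcohol stays untouched.

Step 5
Reactants: 9 (1S,2R,5R,8S)-5-methyl-6-methylidene-2-(propan-2-yl)bicyclo[3.3.0]octane-2,8-diol 8-benzoate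
Product: 10 (1S,2R,5R,6R,8S)-5,6-dimethyl-2-(propan-2-yl)-6-[(triethylsilyl)peroxy]bicyclo[3.3.0]octane-2,8-diol 8-benzoate
Conditions: Co(thd)2 (5 mol %), Et3SiH, O2 (1 atm), ClCH2CH2Cl, 23 °C
Reagents that add atoms: triethylsilane CC[SiH](CC)CC; dioxygen O=O
Why: Mukaiyama–Isayama silylperoxidation (Co–H hydrogen-atom transfer, O2 capture of the tertiary radical, silyl transfer) is Markovnikov-selective for the 1,1-disubstituted alkene and puts the O–O trigger on the ring-B carbon only, so the free tertiary alcohol at C-2 is not activated.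

Step 6
Reactants: 10 (1S,2R,5R,6R,8S)-5,6-dimethyl-2-(propan-2-yl)-6-[(triethylsilyl)peroxy]bicyclo[3.3.0]octane-2,8-diol 8-benzoate; 11 ethenyl(triphenyl)phosphonium bromide
Product: 13 (3R,3aS,4S,8aR)-3-hydroxy-6,8a-dimethyl-3-(propan-2-yl)-1,2,3,3a,4,5,8,8a-octahydroazulen-4-yl benzoate, via keto ylide 12 (not isolated)
Conditions: Fe(acac)2 (2.5 equiv), 11 (1.5 equiv), degassed MeCN–THF, 0→50 °C
Reagents that add atoms: none
Why: Proposed new method: Fe(II) cleaves the O–O bond, the tertiary alkoxy radical undergoes β-scission of the C-5–C-6 bond to the tertiary ring-fusion radical and a methyl ketone, the nucleophilic radical adds to the vinylphosphonium, a second Fe(II) reduces the electrophilic α-phosphonio radical to ylide 12, and intramolecular Wittig olefination of the newly freed ketone closes the seven-membered ring (7-exo-trig addition to C=O, then oxaphosphetane collapse). The closest known reaction types are alkyl-radical generation from alkylsilyl peroxides with Fe or Cu, ring expansion of cycloalkanols by alkoxy-radical β-scission and re-closure, and radical–polar crossover of vinylphosphonium salts to ylides for carbonyl olefination; new is their union, in which the scission product serves as both radical and carbonyl partner. The only new stereocentre, C-8a, is set in the radical addition: the planar cyclopentyl radical should be attacked anti to the branched side chain on the neighbouring carbon, which gives the trans ring fusion. The step needs O–O activation at ring B only (secured by where step 5 placed the peroxide), scission toward the tertiary radical rather than CH2 or CH3 (secured by the quaternary ring-fusion carbon and relief of diquinane strain), and ylide attack at the ketone rather than the benzoate (secured by the higher electrophilicity of the ketone). No external base is present and acetylacetonate-bound Fe(III) is too weak an oxidant to re-oxidise the ylide, so the β-benzoyloxy ketone is not exposed to elimination conditions.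

Step 7
Reactants: 13 (3R,3aS,4S,8aR)-3-hydroxy-6,8a-dimethyl-3-(propan-2-yl)-1,2,3,3a,4,5,8,8a-octahydroazulen-4-yl benzoate
Product: 14 (3R,3aS,4S,6R,7S,8aR)-6,7-epoxy-3-hydroxy-6,8a-dimethyl-3-(propan-2-yl)decahydroazulen-4-yl benzoate
Conditions: mCPBA, NaHCO3, CH2Cl2, 0 °C
Reagents that add atoms: 3-chloroperoxybenzoic acid OOC(=O)c1cccc(Cl)c1
Why: Prilezhaev epoxidation of the trisubstituted alkene should occur anti to the axial angular methyl group on C-8a, delivering oxygen to the α face and setting C-6 (R) and C-7 (S); the benzoate and the hindered tertiary alcohol do not react.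

## Compound list

1 | 4,4-diethoxybut-1-yne | C#CCC(OCC)OCC | starting material
2 | 3-methylcyclopent-2-en-1-one | CC1=CC(=O)CC1 | starting material
3 | (4,4-diethoxybut-1-en-2-yl)bis(2-methylpropyl)alumane | C=C(CC(OCC)OCC)[Al](CC(C)C)CC(C)C | intermediate
4 | {[(3R)-3-(4,4-diethoxybut-1-en-2-yl)-3-methylcyclopent-1-en-1-yl]oxy}bis(2-methylpropyl)alumane | CC(C)C[Al](CC(C)C)OC1=C[C@](C)(C(=C)CC(OCC)OCC)CC1 | intermediate
5 | (3S)-2-bromo-3-(4,4-diethoxybut-1-en-2-yl)-3-methylcyclopentan-1-one (C-2 epimers) | O=C1CC[C@@](C)(C(=C)CC(OCC)OCC)C1Br | intermediate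
6 | 3-[(1S)-2-bromo-1-methyl-3-oxocyclopentyl]but-3-enal (bromide epimers) | O=C1CC[C@@](C)(C(=C)CC=O)C1Br | intermediate
7 | (1S,5R,8R)-8-hydroxy-5-methyl-6-methylidenebicyclo[3.3.0]octan-2-one (cis-fused, OH endo) | O=C1CC[C@@]2(C)C(=C)C[C@@H](O)[C@@H]12 | intermediate
8 | (1S,2R,5R,8R)-5-methyl-6-methylidene-2-(propan-2-yl)bicyclo[3.3.0]octane-2,8-diol (both OH endo, isopropyl exo) | CC(C)[C@]1(O)CC[C@@]2(C)C(=C)C[C@@H](O)[C@@H]12 | intermediate
9 | (1S,2R,5R,8S)-5-methyl-6-methylidene-2-(propan-2-yl)bicyclo[3.3.0]octane-2,8-diol 8-benzoate (benzoate exo) | CC(C)[C@]1(O)CC[C@@]2(C)C(=C)C[C@H](OC(=O)c3ccccc3)[C@@H]12 | intermediate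
10 | (1S,2R,5R,6R,8S)-5,6-dimethyl-2-(propan-2-yl)-6-[(triethylsilyl)peroxy]bicyclo[3.3.0]octane-2,8-diol 8-benzoate | CC(C)[C@]1(O)CC[C@@]2(C)[C@](C)(OO[Si](CC)(CC)CC)C[C@H](OC(=O)c3ccccc3)[C@@H]12 | intermediate
11 | ethenyl(triphenyl)phosphonium bromide | C=C[P+](c1ccccc1)(c1ccccc1)c1ccccc1.[Br-] | starting material
12 | ylide of (1S)-1-[(1S,2R,5R)-2-hydroxy-5-methyl-2-(propan-2-yl)-5-[2-(triphenylphosphonio)ethyl]cyclopentyl]-3-oxobutyl benzoate | CC(C)[C@]1(O)CC[C@](C)(C[CH-][P+](c2ccccc2)(c2ccccc2)c2ccccc2)[C@H]1[C@H](CC(C)=O)OC(=O)c1ccccc1 | intermediate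
13 | (3R,3aS,4S,8aR)-3-hydroxy-6,8a-dimethyl-3-(propan-2-yl)-1,2,3,3a,4,5,8,8a-octahydroazulen-4-yl benzoate (trans-fused) | CC(C)[C@]1(O)CC[C@]2(C)CC=C(C)C[C@H](OC(=O)c3ccccc3)[C@H]21 | intermediate
14 | (3R,3aS,4S,6R,7S,8aR)-6,7-epoxy-3-hydroxy-6,8a-dimethyl-3-(propan-2-yl)decahydroazulen-4-yl benzoate | CC(C)[C@]1(O)CC[C@]2(C)C[C@@H]3O[C@]3(C)C[C@H](OC(=O)c3ccccc3)[C@H]21 | target

## Summary

Total step count: 7. Longest linear sequence: 7 steps (from 1 and 2).

Steps most likely to fail:

1. Step 6 (Proposed new method). The tertiary radical may be captured by iron-bound halide or hydrogen before it adds to the vinylphosphonium, or the α-phosphonio radical may be quenched by hydrogen abstraction so that no ylide forms. Fallback with known reaction types, setting out from 10: Fe(II)-mediated fragmentation in the presence of allyl phenyl sulfone (radical allylation) should give the allyl ketone (1S)-1-[(1S,2R,5R)-2-hydroxy-5-methyl-2-(propan-2-yl)-5-(prop-2-en-1-yl)cyclopentyl]-3-oxobutyl benzoate F1. Ozonolysis of its only alkene (O3, then Me2S) should give the keto aldehyde F2. Intramolecular McMurry coupling (TiCl3, Zn–Cu, DME, reflux) would then close the seven-membered ring as the same alkene, returning to the route at 13.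

2. Step 2. The exocyclic double bond may migrate into conjugation with the aldehyde during acetal cleavage, before the samarium enolate is formed. Fallback, setting out from 2: the step 1 sequence is run with commercial tert-butyl(but-3-yn-1-yloxy)dimethylsilane in place of 1 to give the silyl ether F3. HF·pyridine would give the primary alcohol F4, and buffered Dess–Martin oxidation would reveal the aldehyde under neutral conditions, returning to the route at 6, which is treated with SmI2 at once.

3. Step 4. Elimination to a cyclopentene may compete with substitution at the hindered concave carbinol. Fallback, setting out from 8: Dess–Martin oxidation of the secondary alcohol should give the hydroxy ketone F5. Hydride delivery from the tertiary alkoxide side (Me4NBH(OAc)3, MeCN–AcOH, −20 °C) should give the anti (exo) diol F6. Benzoylation with retention (BzCl, DMAP, pyridine) returns to the route at 9.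

Further compounds
F1 | step 6 | (1S)-1-[(1S,2R,5R)-2-hydroxy-5-methyl-2-(propan-2-yl)-5-(prop-2-en-1-yl)cyclopentyl]-3-oxobutyl benzoate | CC(C)[C@]1(O)CC[C@](C)(CC=C)[C@H]1[C@H](CC(C)=O)OC(=O)c1ccccc1
F2 | step 6 | (1S)-1-[(1S,2R,5R)-2-hydroxy-5-methyl-5-(2-oxoethyl)-2-(propan-2-yl)cyclopentyl]-3-oxobutyl benzoate | CC(C)[C@]1(O)CC[C@](C)(CC=O)[C@H]1[C@H](CC(C)=O)OC(=O)c1ccccc1
F3 | step 2 | (3S)-2-bromo-3-{4-[(tert-butyldimethylsilyl)oxy]but-1-en-2-yl}-3-methylcyclopentan-1-one | O=C1CC[C@@](C)(C(=C)CCO[Si](C)(C)C(C)(C)C)C1Br
F4 | step 2 | (3S)-2-bromo-3-(4-hydroxybut-1-en-2-yl)-3-methylcyclopentan-1-one | O=C1CC[C@@](C)(C(=C)CCO)C1Br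
F5 | step 4 | (1R,2R,5R)-2-hydroxy-5-methyl-6-methylidene-2-(propan-2-yl)bicyclo[3.3.0]octan-8-one | CC(C)[C@]1(O)CC[C@@]2(C)C(=C)CC(=O)[C@@H]12
F6 | step 4 | (1S,2R,5R,8S)-5-methyl-6-methylidene-2-(propan-2-yl)bicyclo[3.3.0]octane-2,8-diol | CC(C)[C@]1(O)CC[C@@]2(C)C(=C)C[C@H](O)[C@@H]12
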